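**Plan**
1. Retrosynthesis: the flavonol pyranone (ring F) is cut at O1–C2 and C3–C4 (Baker–Venkataraman logic), leaving a flavan whose C4 carries an oxygenated aryl (ring D). The flavan is then cut at C4–C4a, at O1–C2 and at the C3–C4 oxirane, back to a chalcone from a ring-B acetophenone and a ring-D aldehyde.
2. Enabling feature: flavan C4 is a diarylmethine trans to O3, and the ring-A carbon C4a bonded to it is ortho to O1 and para to O7. An O1–C2 aryl ether of a C3–C4 epoxide can therefore close ring C by attack of C4a on benzylic C4, which the para oxygen of ring D activates.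
3. Forward order: chalcone → trans-epoxide → anti epoxy alcohol → ring-A aryl ether → ring C (C4–C4a) → ring-D phenol unmasked, C-acylated at its ortho carbon and esterified with the ring-E acid → ring F → global hydrogenolysis.
4. Stereochemistry: the two oxirane centres come from a poly-L-leucine (Juliá–Colonna) epoxidation, C2 from chelation-controlled reduction followed by Mitsunobu inversion, and the final C4 configuration from inversion at C4 in the epoxide opening (trans-epoxide → 3,4-trans, 2,3-cis carried through).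

Key step: step 11

Remark: flavan numbering (O1, C2, C3, C4, C4a–C8a) is used for the chain carbons from the chalcone onward; rings are lettered A/C/B (flavan benzo, pyran, 2-aryl) and D/F/E (flavonol benzo, pyranone, 2-aryl); poly-L-leucine, 3,4-bis(benzyloxy)benzoic acid and (benzyloxymethyl)tributylstannane are taken as purchasable.

**Step 1**
Reactants: 1 pyrogallol
Product: 2 2,2-diphenyl-1,3-benzodioxol-4-ol (ring-A phenol)
Conditions: Ph2CCl2, Ph2O, 175 °C
Reagents that add atoms: dichlorodiphenylmethane, ClC(Cl)(c1ccccc1)c1ccccc1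
Why: Catechol ketalisation with a gem-dichloride (diphenylmethylene ketal formation) should bridge one vicinal pair of hydroxyls, both pairs of pyrogallol being equivalent, and leave one free phenol next to the ketal oxygen as the future O1 of the flavan.

**Step 2**
Reactants: 3 3',4'-dihydroxyacetophenone
Product: 4 3',4'-bis(benzyloxy)acetophenone (ring-B ketone)
Conditions: BnBr, K2CO3, DMF, 60 °C
Reagents that add atoms: benzyl bromide, BrCc1ccccc1
Why: Williamson ether synthesis on both phenoxides should give the bis(benzyl) ether, which is stable to every later step and is removed only in the final hydrogenolysis.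

**Step 3**
Reactants: 5 methyl gallate
Product: 6 methyl 7-hydroxy-2,2-diphenyl-1,3-benzodioxole-5-carboxylate
Conditions: Ph2CCl2, neat, 180 °C
Reagents that add atoms: dichlorodiphenylmethane, ClC(Cl)(c1ccccc1)c1ccccc1
Why: The same gem-dichloride catechol ketalisation should tie up two adjacent hydroxyls of the symmetric gallate (either pair gives the same product) and leave the third free for separate protection.

**Step 4**
Reactants: 6 methyl 7-hydroxy-2,2-diphenyl-1,3-benzodioxole-5-carboxylate
Product: 7 methyl 7-(allyloxy)-2,2-diphenyl-1,3-benzodioxole-5-carboxylate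
Conditions: allyl bromide, K2CO3, DMF, 50 °C
Reagents that add atoms: allyl bromide, C=CCBr
Why: Williamson allylation of the remaining phenol should install a group that survives base, hydride, Mitsunobu and acidic conditions and is later removable by Pd(0) without touching benzyl ethers or ketals.

**Step 5**
Reactants: 7 methyl 7-(allyloxy)-2,2-diphenyl-1,3-benzodioxole-5-carboxylate
Product: 8 [7-(allyloxy)-2,2-diphenyl-1,3-benzodioxol-5-yl]methanol
Conditions: LiAlH4, THF, 0 °C
Reagents that add atoms: none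
Why: Hydride reduction of the aryl ester with LiAlH4 should give the benzylic alcohol and leave the allyl ether and the ketal untouched.

**Step 6**
Reactants: 8 [7-(allyloxy)-2,2-diphenyl-1,3-benzodioxol-5-yl]methanol
Product: 9 7-(allyloxy)-2,2-diphenyl-1,3-benzodioxole-5-carbaldehyde (ring-D aldehyde)
Conditions: MnO2, CH2Cl2, rt
Reagents that add atoms: none
Why: MnO2 oxidation is selective for benzylic alcohols and should stop at the aldehyde without attacking the allyl group.

**Step 7**
Reactants: 4 3',4'-bis(benzyloxy)acetophenone; 9 7-(allyloxy)-2,2-diphenyl-1,3-benzodioxole-5-carbaldehyde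
Product: 10 (E)-3-[7-(allyloxy)-2,2-diphenyl-1,3-benzodioxol-5-yl]-1-[3,4-bis(benzyloxy)phenyl]prop-2-en-1-one (chalcone)
Conditions: KOH (aq.), EtOH/THF, rt
Reagents that add atoms: none
Why: Claisen–Schmidt (crossed aldol) condensation of a methyl ketone with a non-enolisable aldehyde, followed by E1cB dehydration, should give the E-enone only.

**Step 8**
Reactants: 10 chalcone
Product: 11 [(2R,3S)-3-(7-allyloxy-2,2-diphenyl-1,3-benzodioxol-5-yl)oxiran-2-yl][3,4-bis(benzyloxy)phenyl]methanone (trans-epoxy ketone)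
Conditions: poly-L-leucine, urea–H2O2, DBU, THF, rt
Reagents that add atoms: urea–hydrogen peroxide, NC(N)=O.OO
Why: Juliá–Colonna epoxidation (Weitz–Scheffer addition of hydroperoxide inside the helical poly-L-leucine) should give the trans-(2R,3S)-epoxy ketone, the L-polymer fixing both oxirane centres (the future C3 and, before inversion, C4) and the alkene geometry fixing their trans relation.

**Step 9**
Reactants: 11 trans-epoxy ketone
Product: 12 (S)-[3,4-bis(benzyloxy)phenyl][(2S,3S)-3-(7-allyloxy-2,2-diphenyl-1,3-benzodioxol-5-yl)oxiran-2-yl]methanol (anti epoxy alcohol)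
Conditions: Zn(BH4)2, Et2O/CH2Cl2, −20 °C; then NH4Cl (aq.)
Reagents that add atoms: none
Why: Chelation-controlled hydride reduction, in which Zn(II) bridges the carbonyl and oxirane oxygens and hydride enters from the face anti to the oxirane Cβ, should give the anti (erythro) epoxy alcohol, i.e. the (S)-carbinol.

**Step 10**
Reactants: 12 anti epoxy alcohol; 2 2,2-diphenyl-1,3-benzodioxol-4-ol
Product: 13 4-{(R)-[3,4-bis(benzyloxy)phenyl][(2R,3S)-3-(7-allyloxy-2,2-diphenyl-1,3-benzodioxol-5-yl)oxiran-2-yl]methoxy}-2,2-diphenyl-1,3-benzodioxole (syn aryl ether of the trans-epoxide: ring A on O1, ring B on C2, ring D on C4)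
Conditions: PPh3, DIAD, toluene, 0 °C → rt
Reagents that add atoms: none
Why: Mitsunobu etherification should displace the activated carbinol oxygen by the phenoxide of 2 in an SN2 process with inversion, giving the (R)-configured syn (threo) ether, while the electron-withdrawing oxirane next to the carbinol disfavours ionisation.

**Step 11**
Reactants: 13 syn aryl ether of the trans-epoxide
Product: 14 (2R,3R,4S)-4-[7-(allyloxy)-2,2-diphenyl-1,3-benzodioxol-5-yl]-2-[3,4-bis(benzyloxy)phenyl]-7,8-[(diphenylmethylene)dioxy]chroman-3-ol (2,3-cis-3,4-trans 4-arylflavan-3-ol)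
Conditions: HFIP/CH2Cl2 (4:1), 0.01 M, 0 °C → rt
Reagents that add atoms: none
Why: HFIP hydrogen-bonds to the oxirane oxygen, the benzylic C4–O bond is weakened by the para ketal oxygen of ring D, and ring-A carbon C4a (ortho to O1, para to O7) attacks C4 from the side opposite the departing oxygen, after which proton loss from the Wheland intermediate restores ring A and leaves the C3 hydroxyl. The closest known reaction is the intramolecular Friedel–Crafts epoxide–arene cyclisation of 3-aryl-glycidyl aryl ethers to trans-4-arylchroman-3-ols. Ring C closes in the 6-endo mode (both oxirane carbons end up in the ring), which the benzylic activation of C4 favours over 5-exo attack at C3. The only new stereocentre, C4, is set by inversion at the oxirane carbon installed in step 8, so the trans-epoxide gives the 3,4-trans product, and C2 and C3 pass through unchanged to complete the 2,3-cis-3,4-trans triad. The step needs C4 over C3 attack, ring A over ring B as nucleophile, and displacement ahead of free-cation chemistry (hydride shift to a ketone, scrambling at C4): the para oxygen of ring D fixes the site, C4a has two ortho/para oxygens whereas the reachable ring-B carbon has one and could only close a five-membered ring in a 5-endo mode, and the short O1–C2 tether holds C4a behind the C4–O bond. The inductive pull of the C3 oxygen should keep the benzylic O1–C2 ether from ionising in this mildly acidic medium, and high dilution suppresses intermolecular alkylation.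

**Step 12**
Reactants: 14 4-arylflavan-3-ol
Product: 15 (2R,3R,4S)-4-[7-(allyloxy)-2,2-diphenyl-1,3-benzodioxol-5-yl]-3-(benzyloxy)-2-[3,4-bis(benzyloxy)phenyl]-7,8-[(diphenylmethylene)dioxy]chroman
Conditions: NaH, BnBr, TBAI (cat.), DMF, 0 °C → rt
Reagents that add atoms: benzyl bromide, BrCc1ccccc1
Why: Williamson benzylation of the sodium alkoxide should cap the only free hydroxyl, so that it is neither oxidised in step 16 nor acylated in step 17.

**Step 13**
Reactants: 15 3-O-benzyl allyl ether
Product: 16 (2R,3R,4S)-3-(benzyloxy)-2-[3,4-bis(benzyloxy)phenyl]-4-(7-hydroxy-2,2-diphenyl-1,3-benzodioxol-5-yl)-7,8-[(diphenylmethylene)dioxy]chroman (ring-D phenol)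
Conditions: Pd(PPh3)4 (cat.), morpholine, THF, rt
Reagents that add atoms: none
Why: Pd(0)-catalysed allyl transfer to morpholine (Tsuji–Trost deallylation) should unmask the ring-D phenol selectively, since benzyl ethers and ketals are inert to Pd(0).

**Step 14**
Reactants: 16 ring-D phenol
Product: 18 (2R,3R,4S)-3-(benzyloxy)-2-[3,4-bis(benzyloxy)phenyl]-4-(6-formyl-7-hydroxy-2,2-diphenyl-1,3-benzodioxol-5-yl)-7,8-[(diphenylmethylene)dioxy]chroman, via salicyl alcohol 17 (not isolated)
Conditions: MgCl2, Et3N, (CH2O)n, THF, reflux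
Reagents that add atoms: paraformaldehyde (formaldehyde), C=O
Why: Magnesium-mediated ortho-formylation (Casnati–Skattebøl) should deliver formaldehyde through the Mg phenoxide chelate to the only hydrogen-bearing ortho carbon, not to the free para carbon, giving salicyl alcohol 17, which is oxidised in the flask by hydride transfer to a second formaldehyde.

**Step 15**
Reactants: 18 ring-D salicylaldehyde
Product: 19 (2R,3R,4S)-3-(benzyloxy)-4-{6-[2-(benzyloxy)-1-hydroxyethyl]-7-hydroxy-2,2-diphenyl-1,3-benzodioxol-5-yl}-2-[3,4-bis(benzyloxy)phenyl]-7,8-[(diphenylmethylene)dioxy]chroman (carbinol epimers)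
Conditions: BnOCH2SnBu3, n-BuLi, THF, −78 °C (2.2 equiv of the lithium reagent); then 18; NH4Cl (aq.)
Reagents that add atoms: (benzyloxymethyl)tributylstannane, CCCC[Sn](CCCC)(CCCC)COCc1ccccc1
Why: 1,2-Addition of an α-alkoxy organolithium made by tin–lithium exchange should install the CH2OBn carbon, the first equivalent being spent on the phenol, and the new carbinol centre, formed as a mixture, is erased in step 16.

**Step 16**
Reactants: 19 carbinol
Product: 20 (2R,3R,4S)-3-(benzyloxy)-4-{6-[(benzyloxy)acetyl]-7-hydroxy-2,2-diphenyl-1,3-benzodioxol-5-yl}-2-[3,4-bis(benzyloxy)phenyl]-7,8-[(diphenylmethylene)dioxy]chroman (ortho-hydroxyaryl benzyloxymethyl ketone)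
Conditions: MnO2, CH2Cl2, rt
Reagents that add atoms: none
Why: MnO2 oxidation of the benzylic secondary alcohol should give the aryl ketone while tolerating the free phenol and all ether groups.

**Step 17**
Reactants: 20 ortho-hydroxyaryl ketone; 21 3,4-bis(benzyloxy)benzoic acid
Product: 22 (2R,3R,4S)-3-(benzyloxy)-4-{6-[(benzyloxy)acetyl]-7-[3,4-bis(benzyloxy)benzoyloxy]-2,2-diphenyl-1,3-benzodioxol-5-yl}-2-[3,4-bis(benzyloxy)phenyl]-7,8-[(diphenylmethylene)dioxy]chroman (aryl ester)
Conditions: DCC, DMAP (cat.), CH2Cl2, rt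
Reagents that add atoms: none
Why: Steglich esterification of the phenol with the ring-E acid should give the aryl ester needed for acyl transfer, the only other hydroxyl having been benzylated in step 12.

**Step 18**
Reactants: 22 aryl ester
Product: 24 3-(benzyloxy)-2-[3,4-bis(benzyloxy)phenyl]-5-{(2R,3R,4S)-3-(benzyloxy)-2-[3,4-bis(benzyloxy)phenyl]-7,8-[(diphenylmethylene)dioxy]chroman-4-yl}-7,8-[(diphenylmethylene)dioxy]-4H-chromen-4-one, via β-diketone 23 (not isolated)
Conditions: LiHMDS, THF, −20 °C → rt; AcOH; then p-TsOH·H2O (cat.), toluene, 50 °C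
Reagents that add atoms: none
Why: Baker–Venkataraman rearrangement (the enolate of the α-benzyloxy ketone attacks the neighbouring aryl ester in an intramolecular Claisen acyl transfer) should give β-diketone 23, whose phenol then adds to the aroyl carbonyl and loses water under mild acid (6-exo-trig cyclodehydration) to form the 3-benzyloxychromen-4-one ring F.

**Step 19**
Reactants: 24 fully protected target
Product: 25 2-(3,4-dihydroxyphenyl)-5-[(2R,3R,4S)-2-(3,4-dihydroxyphenyl)-3,7,8-trihydroxychroman-4-yl]-3,7,8-trihydroxy-4H-chromen-4-one (CNP0395591.1)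
Conditions: H2 (1 atm), Pd(OH)2/C, THF/MeOH (degassed), rt
Reagents that add atoms: none
Why: Catalytic hydrogenolysis should cleave the six O-benzyl groups and both diphenylmethylene ketals in one operation, while the cyclic O1–C2 ether of the flavan and the chromone double bond are expected to survive if the reaction is stopped once the protecting groups are gone.

**Compound list**
1 | pyrogallol | Oc1cccc(O)c1O | starting material
2 | 2,2-diphenyl-1,3-benzodioxol-4-ol | Oc1cccc2OC(c3ccccc3)(c3ccccc3)Oc12 | intermediate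
3 | 3',4'-dihydroxyacetophenone | CC(=O)c1ccc(O)c(O)c1 | starting material
4 | 3',4'-bis(benzyloxy)acetophenone | CC(=O)c1ccc(OCc2ccccc2)c(OCc2ccccc2)c1 | intermediate
5 | methyl gallate | COC(=O)c1cc(O)c(O)c(O)c1 | starting material
6 | methyl 7-hydroxy-2,2-diphenyl-1,3-benzodioxole-5-carboxylate | COC(=O)c1cc(O)c2OC(c3ccccc3)(c3ccccc3)Oc2c1 | intermediate
7 | methyl 7-(allyloxy)-2,2-diphenyl-1,3-benzodioxole-5-carboxylate | COC(=O)c1cc(OCC=C)c2OC(c3ccccc3)(c3ccccc3)Oc2c1 | intermediate
8 | [7-(allyloxy)-2,2-diphenyl-1,3-benzodioxol-5-yl]methanol | OCc1cc(OCC=C)c2OC(c3ccccc3)(c3ccccc3)Oc2c1 | intermediate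
9 | 7-(allyloxy)-2,2-diphenyl-1,3-benzodioxole-5-carbaldehyde | O=Cc1cc(OCC=C)c2OC(c3ccccc3)(c3ccccc3)Oc2c1 | intermediate
10 | (E)-chalcone from 4 and 9 | O=C(/C=C/c1cc(OCC=C)c2OC(c3ccccc3)(c3ccccc3)Oc2c1)c1ccc(OCc2ccccc2)c(OCc2ccccc2)c1 | intermediate
11 | (2R,3S)-trans-epoxy ketone | O=C(c1ccc(OCc2ccccc2)c(OCc2ccccc2)c1)[C@@H]1O[C@H]1c1cc(OCC=C)c2OC(c3ccccc3)(c3ccccc3)Oc2c1 | intermediate
12 | anti epoxy alcohol, (S)-carbinol, (2S,3S)-oxirane | O[C@@H](c1ccc(OCc2ccccc2)c(OCc2ccccc2)c1)[C@@H]1O[C@H]1c1cc(OCC=C)c2OC(c3ccccc3)(c3ccccc3)Oc2c1 | intermediate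
13 | syn aryl ether of the trans-epoxide, (R)-ether carbon, (2R,3S)-oxirane | c1ccc2OC(c3ccccc3)(c3ccccc3)Oc2c1O[C@H](c1ccc(OCc2ccccc2)c(OCc2ccccc2)c1)[C@@H]1O[C@H]1c1cc(OCC=C)c2OC(c3ccccc3)(c3ccccc3)Oc2c1 | intermediate
14 | (2R,3R,4S)-4-arylflavan-3-ol (ring D with O-allyl) | C=CCOc1cc(cc2OC(c3ccccc3)(c3ccccc3)Oc12)[C@H]1c2ccc3OC(c4ccccc4)(c4ccccc4)Oc3c2O[C@H](c2ccc(OCc3ccccc3)c(OCc3ccccc3)c2)[C@@H]1O | intermediate
15 | 3-O-benzyl ether of 14 | C=CCOc1cc(cc2OC(c3ccccc3)(c3ccccc3)Oc12)[C@H]1c2ccc3OC(c4ccccc4)(c4ccccc4)Oc3c2O[C@H](c2ccc(OCc3ccccc3)c(OCc3ccccc3)c2)[C@@H]1OCc1ccccc1 | intermediate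
16 | ring-D phenol | Oc1cc(cc2OC(c3ccccc3)(c3ccccc3)Oc12)[C@H]1c2ccc3OC(c4ccccc4)(c4ccccc4)Oc3c2O[C@H](c2ccc(OCc3ccccc3)c(OCc3ccccc3)c2)[C@@H]1OCc1ccccc1 | intermediate
17 | ring-D salicyl alcohol (ortho-hydroxymethyl phenol) | Oc1c(CO)c(cc2OC(c3ccccc3)(c3ccccc3)Oc12)[C@H]1c2ccc3OC(c4ccccc4)(c4ccccc4)Oc3c2O[C@H](c2ccc(OCc3ccccc3)c(OCc3ccccc3)c2)[C@@H]1OCc1ccccc1 | intermediate
18 | ring-D salicylaldehyde | Oc1c(C=O)c(cc2OC(c3ccccc3)(c3ccccc3)Oc12)[C@H]1c2ccc3OC(c4ccccc4)(c4ccccc4)Oc3c2O[C@H](c2ccc(OCc3ccccc3)c(OCc3ccccc3)c2)[C@@H]1OCc1ccccc1 | intermediate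
19 | 2-(benzyloxy)-1-hydroxyethyl phenol (carbinol epimers) | Oc1c(C(O)COCc2ccccc2)c(cc2OC(c3ccccc3)(c3ccccc3)Oc12)[C@H]1c2ccc3OC(c4ccccc4)(c4ccccc4)Oc3c2O[C@H](c2ccc(OCc3ccccc3)c(OCc3ccccc3)c2)[C@@H]1OCc1ccccc1 | intermediate
20 | ortho-hydroxyaryl benzyloxymethyl ketone | Oc1c(C(=O)COCc2ccccc2)c(cc2OC(c3ccccc3)(c3ccccc3)Oc12)[C@H]1c2ccc3OC(c4ccccc4)(c4ccccc4)Oc3c2O[C@H](c2ccc(OCc3ccccc3)c(OCc3ccccc3)c2)[C@@H]1OCc1ccccc1 | intermediate
21 | 3,4-bis(benzyloxy)benzoic acid | OC(=O)c1ccc(OCc2ccccc2)c(OCc2ccccc2)c1 | starting material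
22 | aryl 3,4-bis(benzyloxy)benzoate of 20 | O=C(Oc1c(C(=O)COCc2ccccc2)c(cc2OC(c3ccccc3)(c3ccccc3)Oc12)[C@H]1c2ccc3OC(c4ccccc4)(c4ccccc4)Oc3c2O[C@H](c2ccc(OCc3ccccc3)c(OCc3ccccc3)c2)[C@@H]1OCc1ccccc1)c1ccc(OCc2ccccc2)c(OCc2ccccc2)c1 | intermediate
23 | 2-benzyloxy-1,3-diketone (Baker–Venkataraman product) | Oc1c(C(=O)C(OCc2ccccc2)C(=O)c2ccc(OCc3ccccc3)c(OCc3ccccc3)c2)c(cc2OC(c3ccccc3)(c3ccccc3)Oc12)[C@H]1c2ccc3OC(c4ccccc4)(c4ccccc4)Oc3c2O[C@H](c2ccc(OCc3ccccc3)c(OCc3ccccc3)c2)[C@@H]1OCc1ccccc1 | intermediate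
24 | fully protected target (six O-benzyl, two diphenylmethylene ketals) | O=c1c(OCc2ccccc2)c(-c2ccc(OCc3ccccc3)c(OCc3ccccc3)c2)oc2c3OC(c4ccccc4)(c4ccccc4)Oc3cc([C@H]3c4ccc5OC(c6ccccc6)(c6ccccc6)Oc5c4O[C@H](c4ccc(OCc5ccccc5)c(OCc5ccccc5)c4)[C@@H]3OCc3ccccc3)c12 | intermediate
25 | CNP0395591.1 | O=c1c(O)c(-c2ccc(O)c(O)c2)oc2c(O)c(O)cc([C@H]3c4ccc(O)c(O)c4O[C@H](c4ccc(O)c(O)c4)[C@@H]3O)c12 | target

**Step count**
Total: 19 steps. Longest linear sequence: 17 steps (steps 3–19, from methyl gallate).

**Steps most likely to fail**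

Step 11. The oxirane may ionise fully before ring A engages. C4 could then be attacked from both faces, a hydride could shift from C3 to give a ketone, or the solvent could capture the cation. The fallback sets out from 13 and returns at 14, and replaces the stereospecific opening by a neighbouring-group-controlled cationic closure. Methanolysis of the oxirane at C4 (PPTS, MeOH/CH2Cl2) would give the C4 methyl ether F1, either C4 epimer being usable. Acetylation (Ac2O, pyridine, DMAP) would give the C3 acetate F2. BF3·OEt2 in CH2Cl2 at −78 °C would ionise the methoxy group, the acetate would bridge C3 and C4 as a dioxolanylium ion, and ring A would attack C4 anti to O3 to give the 3-O-acetyl flavan F3. K2CO3 in MeOH would then give 14.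

Step 14. Delivery of formaldehyde to the ortho carbon may stall, because that carbon is flanked by the diarylmethine, and the phenol would then be recovered. The fallback sets out from 15 and returns at 18, and uses the allyl group already present as the carbon source. An aromatic Claisen rearrangement (N,N-diethylaniline, 190 °C) would carry the allyl group intramolecularly to the free ortho carbon, giving the C-allyl phenol F4. Alkene isomerisation (RuHCl(CO)(PPh3)3, toluene, 80 °C) would give the propenyl phenol F5. Lemieux–Johnson cleavage (OsO4 cat., NaIO4, 2,6-lutidine, dioxane/H2O) would give 18.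

Step 10. The electron-rich benzylic oxyphosphonium may ionise in part, eroding the configuration at C2, or the hindered phenol may couple too slowly. The fallback sets out from 10 and returns at 13, and forms O1–C2 without breaking the carbinol C–O bond. A CBS reduction of the enone, with the catalyst antipode chosen for the (S)-carbinol, would give the allylic alcohol F6. 3-Bromocatechol and dichlorodiphenylmethane would give 4-bromo-2,2-diphenyl-1,3-benzodioxole F7. Ullmann-type O-arylation of F6 with F7 (CuI, 3,4,7,8-tetramethyl-1,10-phenanthroline, Cs2CO3, toluene, 100 °C) would give, with retention, the allyl aryl ether F8. Shi epoxidation of the trans-alkene (Oxone, K2CO3 buffer) with the enantiomer of the fructose-derived ketone, chosen by analogy with trans-β-alkylstyrenes, would then set the oxirane under reagent control and give 13.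

**Further compounds**
F1 | step 11 | C4 methyl ether of the opened oxirane (3-ol, C4 epimers) | c1ccc2OC(c3ccccc3)(c3ccccc3)Oc2c1O[C@H](c1ccc(OCc2ccccc2)c(OCc2ccccc2)c1)[C@H](O)C(OC)c1cc(OCC=C)c2OC(c3ccccc3)(c3ccccc3)Oc2c1
F2 | step 11 | C3 acetate of F1 | c1ccc2OC(c3ccccc3)(c3ccccc3)Oc2c1O[C@H](c1ccc(OCc2ccccc2)c(OCc2ccccc2)c1)[C@H](OC(C)=O)C(OC)c1cc(OCC=C)c2OC(c3ccccc3)(c3ccccc3)Oc2c1
F3 | step 11 | 3-O-acetyl derivative of 14 | C=CCOc1cc(cc2OC(c3ccccc3)(c3ccccc3)Oc12)[C@H]1c2ccc3OC(c4ccccc4)(c4ccccc4)Oc3c2O[C@H](c2ccc(OCc3ccccc3)c(OCc3ccccc3)c2)[C@@H]1OC(C)=O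
F4 | step 14 | ring-D ortho-C-allyl phenol | Oc1c(CC=C)c(cc2OC(c3ccccc3)(c3ccccc3)Oc12)[C@H]1c2ccc3OC(c4ccccc4)(c4ccccc4)Oc3c2O[C@H](c2ccc(OCc3ccccc3)c(OCc3ccccc3)c2)[C@@H]1OCc1ccccc1
F5 | step 14 | ring-D ortho-(E)-propenyl phenol | Oc1c(/C=C/C)c(cc2OC(c3ccccc3)(c3ccccc3)Oc12)[C@H]1c2ccc3OC(c4ccccc4)(c4ccccc4)Oc3c2O[C@H](c2ccc(OCc3ccccc3)c(OCc3ccccc3)c2)[C@@H]1OCc1ccccc1
F6 | step 10 | (S,E)-allylic alcohol from chalcone 10 | O[C@H](c1ccc(OCc2ccccc2)c(OCc2ccccc2)c1)/C=C/c1cc(OCC=C)c2OC(c3ccccc3)(c3ccccc3)Oc2c1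
F7 | step 10 | 4-bromo-2,2-diphenyl-1,3-benzodioxole | Brc1cccc2OC(c3ccccc3)(c3ccccc3)Oc12
F8 | step 10 | (S,E)-allyl aryl ether (ring A on O1) | c1ccc2OC(c3ccccc3)(c3ccccc3)Oc2c1O[C@H](c1ccc(OCc2ccccc2)c(OCc2ccccc2)c1)/C=C/c1cc(OCC=C)c2OC(c3ccccc3)(c3ccccc3)Oc2c1
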